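**Plan**
1. Retrosynthetic cuts, latest first. Ring C'' is cut at O1''–C2'' (cyclodehydration), C2''–C3'' (Claisen aroylation) and C4''–C4a'' (Friedel–Crafts acetylation). Ring A'' is cut at C8''–C8a'' and C6''–C7'' (benzannulation). Last come C7''–O (acetylide oxidation) and C8–C8'' (Sonogashira coupling on ring A of acacetin).
2. Enabling feature: in ring A'' the biaryl carbon C8'' lies between the oxygenated carbons C7'' and C8a'', and the third oxygen sits on C5'', para to it. A ketene carbonyl carbon, a silyloxy-bearing alkyne carbon and the alkoxy carbon of a 3-alkoxycyclobutenone land on exactly these three positions around the alkyne substituent.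
3. Forward order: rings A, B and C arrive intact in acacetin. C8 is iodinated and alkynylated, and the alkyne is oxygenated. Ring A'' is grown on that alkyne. Ring C'' is closed last, with ring B'' supplied by 4-methoxybenzoyl chloride.
4. The biaryl bond is the former aryl–alkyne bond, so no tetra-ortho-substituted coupling is needed. After desilylation the new ring is locally symmetric, so the acetylation has no regiochemical choice to make.
5. One BCl3 treatment removes the two benzyl ethers and the chelated 5''-ethyl ether and leaves both anisole methyl ethers.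
6. Stereochemistry: the target has no stereocentre. The C8–C8'' axis is not defined in the given structure and is formed racemic.

Key step: step 6

Assumption: the target SMILES fixes no axial configuration, so the racemate about C8–C8'' is the goal; acacetin and 3-ethoxycyclobut-2-en-1-one are taken as catalogue compounds.
Locants: unprimed = chromone from acacetin, 4' = its ring B; double-primed = new chromone, 4''' = its ring B''.

Step 1
Reactants: 1 acacetin (5,7-dihydroxy-4'-methoxyflavone)
Product: 2 5,7-bis(benzyloxy)-4'-methoxyflavone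
Conditions: BnBr (2.6 equiv), K2CO3 (4 equiv), DMF, 80 °C
Reagents that add atoms: benzyl bromide, BrCc1ccccc1
Why: Williamson etherification, in which the acidic 7-OH reacts first and the chelated 5-OH follows on heating in a dipolar aprotic solvent, and in which capping O5 is what later sends the electrophile to C8 and not to C6.

Step 2
Reactants: 2 5,7-bis(benzyloxy)-4'-methoxyflavone
Product: 3 5,7-bis(benzyloxy)-8-iodo-4'-methoxyflavone
Conditions: N-iodosuccinimide (1.1 equiv), CF3CO2H (0.3 equiv), MeCN–CH2Cl2, 0 °C to rt, dark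
Reagents that add atoms: N-iodosuccinimide, O=C1CCC(=O)N1I
Why: Electrophilic aromatic iodination of the only doubly alkoxy-activated ring is known for 5,7-dialkoxyflavones to take place at C8, because C6 is squeezed between two ether groups and C3 and ring B are much less nucleophilic.

Step 3
Reactants: 3 5,7-bis(benzyloxy)-8-iodo-4'-methoxyflavone; 4 trimethylsilylacetylene
Product: 5 5,7-bis(benzyloxy)-4'-methoxy-8-[(trimethylsilyl)ethynyl]flavone
Conditions: PdCl2(PPh3)2 (5 mol %), CuI (10 mol %), Et3N–DMF, 70 °C, sealed tube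
Reagents that add atoms: none
Why: Sonogashira coupling is established on 8-iodo-5,7-dialkoxyflavones, tolerates the pyrone and the ethers, and uses a slim linear partner that copes with the two ortho oxygens once the mixture is warmed.

Step 4
Reactants: 5 5,7-bis(benzyloxy)-4'-methoxy-8-[(trimethylsilyl)ethynyl]flavone
Product: 6 5,7-bis(benzyloxy)-8-ethynyl-4'-methoxyflavone
Conditions: K2CO3 (0.2 equiv), MeOH–CH2Cl2, rt
Reagents that add atoms: none
Why: Carbonate-catalysed methanolysis of the C(sp)–Si bond is the standard protiodesilylation of alkynylsilanes and is too mild to open ring C.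

Step 5
Reactants: 6 5,7-bis(benzyloxy)-8-ethynyl-4'-methoxyflavone
Product: 9 5,7-bis(benzyloxy)-4'-methoxy-8-[(triisopropylsilyloxy)ethynyl]flavone, via lithium acetylide 7 (not isolated), via lithium ynolate 8 (not isolated)
Conditions: LiN(SiMe3)2 (2.3 equiv), t-BuOOH (1.1 equiv, anhydrous in decane), THF, −78 to 0 °C; then i-Pr3SiOSO2CF3 (1.2 equiv), −78 to 0 °C
Reagents that add atoms: tert-butyl hydroperoxide, CC(C)(C)OO; triisopropylsilyl trifluoromethanesulfonate, CC(C)[Si](C(C)C)(C(C)C)OS(=O)(=O)C(F)(F)F; lithium hexamethyldisilazide, [Li]N([Si](C)(C)C)[Si](C)(C)C (supplies only the lithium of 7 and 8)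
Why: Oxidation of a lithium acetylide with lithium tert-butyl peroxide to the ynolate and O-silylation with a bulky silyl triflate is the standard one-flask route from terminal alkyl and aryl alkynes to triisopropylsilyloxyalkynes, and it should tolerate ring C because the amide base is non-nucleophilic, C4=O is a doubly vinylogous ester shielded by the peri benzyloxy group, flavones resist Weitz–Scheffer-type attack by peroxide anions, and the nucleophilic carbon of 8 is buried between O1 and the 7-benzyloxy group.

Step 6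
Reactants: 9 5,7-bis(benzyloxy)-4'-methoxy-8-[(triisopropylsilyloxy)ethynyl]flavone; 10 3-ethoxycyclobut-2-en-1-one
Product: 15 5,7-bis(benzyloxy)-8-[4-ethoxy-2-hydroxy-6-(triisopropylsilyloxy)phenyl]-4'-methoxyflavone, via ethoxyvinylketene 11 (not isolated), via vinylcyclobutenone 12 (not isolated), via dienylketene 13 (not isolated), via cyclohexadienone 14 (not isolated)
Conditions: toluene (0.2 M), 110 °C, sealed tube, 10 (1.5 equiv) added in portions
Reagents that add atoms: none
Why: Heating opens 10 by conrotatory four-electron electrocyclic cleavage of its C1–C4 bond to ethoxyvinylketene 11, whose C=C=O unit adds across the electron-rich triple bond of 9 in a [2+2] cycloaddition to give 4-vinylcyclobutenone 12 (new bonds C8''–C8a'' and C6''–C7''). Under the same conditions 12 reopens to dienylketene 13, and ring A'' closes by disrotatory six-electron electrocyclisation (C4a''–C8a'', the bond that was cleaved in 10) to cyclohexadienone 14, which enolises to phenol 15. The closest known reaction type is the Danheiser benzannulation of cyclobutenones with triisopropylsilyloxyalkynes, which delivers 2-substituted resorcinol monosilyl ethers. The ketene carbonyl carbon becomes C8a'' (free OH), the two alkyne carbons become C8'' and C7'' (OSi), the ketene α-carbon becomes C6'', the ethoxy carbon C5'' and the former ring CH2 C4a''. The one selectivity required is the orientation of the [2+2] step, and it is secured by the silyloxy oxygen, which makes the flavone-bearing alkyne carbon the nucleophilic terminus that attacks the electrophilic ketene carbonyl carbon, so OH and OSi end up flanking the biaryl carbon. No stereocentre survives (the sp3 carbon of 12 is erased on ring opening), the C8–C8'' axis forms racemic, and ring C, the benzyl ethers and the anisole are spectators in a neutral, reagent-free thermolysis.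

Step 7
Reactants: 15 5,7-bis(benzyloxy)-8-[4-ethoxy-2-hydroxy-6-(triisopropylsilyloxy)phenyl]-4'-methoxyflavone
Product: 16 5,7-bis(benzyloxy)-8-(4-ethoxy-2,6-dihydroxyphenyl)-4'-methoxyflavone
Conditions: Bu4NF, AcOH (1.2 equiv each), THF, 0 °C
Reagents that add atoms: none
Why: Fluoride-induced cleavage of the aryl silyl ether, buffered with acetic acid so that ring C never meets basic fluoride, removes a group that was needed only to make the oxygenated alkyne isolable and leaves a ring whose two OH groups and two CH positions are pairwise equivalent.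

Step 8
Reactants: 16 5,7-bis(benzyloxy)-8-(4-ethoxy-2,6-dihydroxyphenyl)-4'-methoxyflavone; 17 acetic anhydride
Product: 18 8-(3-acetyl-4-ethoxy-2,6-dihydroxyphenyl)-5,7-bis(benzyloxy)-4'-methoxyflavone
Conditions: Ac2O (1.1 equiv), BF3·OEt2 (3 equiv), CH2Cl2, 0 °C to rt; then H2O
Reagents that add atoms: none
Why: Friedel–Crafts C-acetylation of phloroglucinol-type phenols with Ac2O and BF3·OEt2 is classical, the dihydroxy-ethoxy ring is by far the most nucleophilic arene in 16, its two free CH positions are enantiotopic so that attack at either gives the same constitution (racemic about the axis), and the first acyl group deactivates the ring towards a second.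

Step 9
Reactants: 18 8-(3-acetyl-4-ethoxy-2,6-dihydroxyphenyl)-5,7-bis(benzyloxy)-4'-methoxyflavone; 19 4-methoxybenzoyl chloride
Product: 21 5,7-bis(benzyloxy)-8-{4-ethoxy-2,6-dihydroxy-3-[3-(4-methoxyphenyl)-3-oxopropanoyl]phenyl}-4'-methoxyflavone, via trilithium salt 20 (not isolated)
Conditions: LiN(SiMe3)2 (4.5 equiv), THF, −78 to −10 °C; 19 (1.05 equiv), −78 °C to rt; aq. HCl
Reagents that add atoms: lithium hexamethyldisilazide, [Li]N([Si](C)(C)C)[Si](C)(C)C (supplies only the lithium of 20)
Why: This is the crossed Claisen acylation of a lithium polyanion, the protecting-group-free variant of the Baker–Venkataraman route to hydroxylated flavones, in which the enolate carbon of 20 outruns the sluggish lithium phenoxides for one equivalent of aroyl chloride and any ester formed on the ortho oxygen would be carried to the same 1,3-diketone by base-induced acyl migration.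

Step 10
Reactants: 21 5,7-bis(benzyloxy)-8-{4-ethoxy-2,6-dihydroxy-3-[3-(4-methoxyphenyl)-3-oxopropanoyl]phenyl}-4'-methoxyflavone
Product: 22 5,7-di-O-benzyl-5''-O-ethyl derivative of the target
Conditions: NaOAc, AcOH, 110 °C
Reagents that add atoms: none
Why: Cyclodehydration of an o-hydroxyaryl 1,3-diketone, the closing stage of the Baker–Venkataraman flavone synthesis, can only engage the hydroxyl ortho to the acyl group, which thereby becomes O1'' while the para hydroxyl becomes 7''-OH, and acetate-buffered acetic acid spares the benzyl ethers.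

Step 11
Reactants: 22 5,7-di-O-benzyl-5''-O-ethyl derivative of the target
Product: 23 target
Conditions: BCl3 (10 equiv), C6HMe5 (8 equiv), CH2Cl2, −78 to 0 °C; then H2O
Reagents that add atoms: none
Why: Lewis-acid ether cleavage with BCl3 and pentamethylbenzene as cation scavenger removes aryl benzyl ethers at low temperature without C-benzylation of the liberated phloroglucinol rings, the same reagent on warming dealkylates the 5''-ethoxy group because it is held in a six-membered boron chelate with C4''=O, and the unchelated 4'- and 4'''-methyl ethers are not attacked by BCl3 at or below 0 °C.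

**Compound list**
1 | acacetin (5,7-dihydroxy-4'-methoxyflavone) | COc1ccc(cc1)-c1cc(=O)c2c(O)cc(O)cc2o1 | starting material
2 | 5,7-bis(benzyloxy)-4'-methoxyflavone | COc1ccc(cc1)-c1cc(=O)c2c(OCc3ccccc3)cc(OCc3ccccc3)cc2o1 | intermediate
3 | 5,7-bis(benzyloxy)-8-iodo-4'-methoxyflavone | COc1ccc(cc1)-c1cc(=O)c2c(OCc3ccccc3)cc(OCc3ccccc3)c(I)c2o1 | intermediate
4 | trimethylsilylacetylene | C#C[Si](C)(C)C | starting material
5 | 5,7-bis(benzyloxy)-4'-methoxy-8-[(trimethylsilyl)ethynyl]flavone | COc1ccc(cc1)-c1cc(=O)c2c(OCc3ccccc3)cc(OCc3ccccc3)c(C#C[Si](C)(C)C)c2o1 | intermediate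
6 | 5,7-bis(benzyloxy)-8-ethynyl-4'-methoxyflavone | COc1ccc(cc1)-c1cc(=O)c2c(OCc3ccccc3)cc(OCc3ccccc3)c(C#C)c2o1 | intermediate
7 | lithium acetylide of 6 (not isolated) | COc1ccc(cc1)-c1cc(=O)c2c(OCc3ccccc3)cc(OCc3ccccc3)c(C#C[Li])c2o1 | intermediate
8 | lithium 2-[5,7-bis(benzyloxy)-4'-methoxyflavon-8-yl]ethynolate (not isolated) | COc1ccc(cc1)-c1cc(=O)c2c(OCc3ccccc3)cc(OCc3ccccc3)c(C#CO[Li])c2o1 | intermediate
9 | 5,7-bis(benzyloxy)-4'-methoxy-8-[(triisopropylsilyloxy)ethynyl]flavone | COc1ccc(cc1)-c1cc(=O)c2c(OCc3ccccc3)cc(OCc3ccccc3)c(C#CO[Si](C(C)C)(C(C)C)C(C)C)c2o1 | intermediate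
10 | 3-ethoxycyclobut-2-en-1-one | CCOC1=CC(=O)C1 | starting material
11 | 3-ethoxybuta-1,3-dien-1-one, the ethoxyvinylketene (not isolated) | C=C(OCC)C=C=O | intermediate
12 | 4-(1-ethoxyethenyl)-2-[5,7-bis(benzyloxy)-4'-methoxyflavon-8-yl]-3-(triisopropylsilyloxy)cyclobut-2-en-1-one, racemic at C4 (not isolated) | COc1ccc(cc1)-c1cc(=O)c2c(OCc3ccccc3)cc(OCc3ccccc3)c(c2o1)C1=C(O[Si](C(C)C)(C(C)C)C(C)C)C(C(=C)OCC)C1=O | intermediate
13 | 5-ethoxy-2-[5,7-bis(benzyloxy)-4'-methoxyflavon-8-yl]-3-(triisopropylsilyloxy)hexa-1,3,5-trien-1-one, carbon chain cis across C3=C4 (not isolated) | COc1ccc(cc1)-c1cc(=O)c2c(OCc3ccccc3)cc(OCc3ccccc3)c(c2o1)C(=C=O)/C(O[Si](C(C)C)(C(C)C)C(C)C)=C\C(=C)OCC | intermediate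
14 | 5-ethoxy-2-[5,7-bis(benzyloxy)-4'-methoxyflavon-8-yl]-3-(triisopropylsilyloxy)cyclohexa-2,4-dien-1-one (not isolated) | COc1ccc(cc1)-c1cc(=O)c2c(OCc3ccccc3)cc(OCc3ccccc3)c(c2o1)C1=C(O[Si](C(C)C)(C(C)C)C(C)C)C=C(OCC)CC1=O | intermediate
15 | 5,7-bis(benzyloxy)-8-[4-ethoxy-2-hydroxy-6-(triisopropylsilyloxy)phenyl]-4'-methoxyflavone, racemic about the biaryl axis | COc1ccc(cc1)-c1cc(=O)c2c(OCc3ccccc3)cc(OCc3ccccc3)c(c2o1)-c1c(O)cc(OCC)cc1O[Si](C(C)C)(C(C)C)C(C)C | intermediate
16 | 5,7-bis(benzyloxy)-8-(4-ethoxy-2,6-dihydroxyphenyl)-4'-methoxyflavone, no stereogenic axis | COc1ccc(cc1)-c1cc(=O)c2c(OCc3ccccc3)cc(OCc3ccccc3)c(c2o1)-c1c(O)cc(OCC)cc1O | intermediate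
17 | acetic anhydride | CC(=O)OC(C)=O | starting material
18 | 8-(3-acetyl-4-ethoxy-2,6-dihydroxyphenyl)-5,7-bis(benzyloxy)-4'-methoxyflavone, racemic about the axis | COc1ccc(cc1)-c1cc(=O)c2c(OCc3ccccc3)cc(OCc3ccccc3)c(c2o1)-c1c(O)cc(OCC)c(C(C)=O)c1O | intermediate
19 | 4-methoxybenzoyl chloride | COc1ccc(cc1)C(Cl)=O | starting material
20 | trilithium salt of 18, bis-phenoxide and ketone enolate (not isolated) | COc1ccc(cc1)-c1cc(=O)c2c(OCc3ccccc3)cc(OCc3ccccc3)c(c2o1)-c1c(O[Li])cc(OCC)c(C(=C)O[Li])c1O[Li] | intermediate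
21 | 5,7-bis(benzyloxy)-8-{4-ethoxy-2,6-dihydroxy-3-[3-(4-methoxyphenyl)-3-oxopropanoyl]phenyl}-4'-methoxyflavone, racemic about the axis, drawn as the diketo tautomer | COc1ccc(cc1)-c1cc(=O)c2c(OCc3ccccc3)cc(OCc3ccccc3)c(c2o1)-c1c(O)cc(OCC)c(C(=O)CC(=O)c3ccc(OC)cc3)c1O | intermediate
22 | 5,7-di-O-benzyl-5''-O-ethyl derivative of the target, racemic about the axis | COc1ccc(cc1)-c1cc(=O)c2c(OCc3ccccc3)cc(OCc3ccccc3)c(c2o1)-c1c(O)cc(OCC)c2c(=O)cc(-c3ccc(OC)cc3)oc12 | intermediate
23 | target, racemic about the axis | COc1ccc(-c2cc(=O)c3c(O)cc(O)c(-c4c(O)cc(O)c5c(=O)cc(-c6ccc(OC)cc6)oc45)c3o2)cc1 | target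

**Step count and weak points**
Total step count: 11. Longest linear sequence: 11 steps (1 to 23).

The three steps most likely to fail:

Step 5. The acetylide, the peroxide anion or the ynolate may attack ring C (C2 or C4) of a second molecule. The base may metalate C3, or the silyl triflate may bind the pyrone carbonyl or silylate the ynolate at carbon.
- The fallback oxygenates the alkyne through trivalent iodine, so that neither a free acetylide nor a peroxide is present. It sets out from 6.
- PhI(OH)OTs in refluxing CHCl3 should convert 6 into the alkynyl(phenyl)iodonium tosylate F1.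
- Catalytic AgOSO2CF3 in MeCN at rt should collapse F1, with loss of the aryl iodide, to the alkynyl tosylate F2.
- One equivalent of MeLi in THF at −78 °C attacks the sulfonyl sulfur of F2 and releases ynolate 8. Ynolate 8 is silylated with i-Pr3SiOSO2CF3 as in step 5, and the route is rejoined at 9.

Step 6. The vinylogous-ester stabilisation of the four-membered ring may retard its electrocyclic opening, and the vinylketene may condense with itself. The [2+2] step may be slowed at an alkyne carbon flanked by O1 and the 7-benzyloxy group, and surplus ketene may esterify the new phenol.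
- The fallback gives up growing the ring and makes the biaryl bond by cross-coupling. It sets out from 3.
- Phloroglucinol is mono-etherified (EtOH, HCl gas) to 5-ethoxyresorcinol F3.
- F3 is protected (MeOCH2Cl, i-Pr2NEt, CH2Cl2) as 1-ethoxy-3,5-bis(methoxymethoxy)benzene F4.
- F4 is lithiated between the two acetal oxygens (n-BuLi, THF, 0 °C) and borylated (B(OMe)3, then mild aqueous acid) to [4-ethoxy-2,6-bis(methoxymethoxy)phenyl]boronic acid F5.
- Suzuki–Miyaura coupling of F5 with 3 (Pd(OAc)2, SPhos, K3PO4, toluene–H2O, 100 °C) should give the bis(methoxymethyl) ether F6.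
- HCl in MeOH at 40 °C removes both acetals from F6 without touching the benzyl ethers, and the route is rejoined at 16.

Step 9. Aroylation may occur on the remote phenoxide oxygen, the hindered diortho-substituted ketone may enolise incompletely, and ring C may erode slowly during the long exposure to excess amide base.
- The fallback builds ring C'' through a chalcone. It sets out from 18.
- BnBr and K2CO3 in refluxing acetone alkylate only the non-chelated hydroxyl and should give 8-[3-acetyl-6-(benzyloxy)-4-ethoxy-2-hydroxyphenyl]-5,7-bis(benzyloxy)-4'-methoxyflavone F7.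
- Claisen–Schmidt condensation of F7 with 4-methoxybenzaldehyde (KOH, EtOH, rt) should give the (E)-chalcone F8.
- Catalytic I2 in DMSO at 130 °C closes and dehydrogenates ring C'' to the 5,7,7''-tri-O-benzyl-5''-O-ethyl derivative F9 of the target.
- The conditions of step 11 applied to F9 bring the route back at 23.

**Further compounds**
F1 | step 5 | {[5,7-bis(benzyloxy)-4'-methoxyflavon-8-yl]ethynyl}(phenyl)iodonium 4-toluenesulfonate | COc1ccc(cc1)-c1cc(=O)c2c(OCc3ccccc3)cc(OCc3ccccc3)c(C#C[I+]c3ccccc3)c2o1.Cc1ccc(cc1)S(=O)(=O)[O-]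
F2 | step 5 | [5,7-bis(benzyloxy)-4'-methoxyflavon-8-yl]ethynyl 4-toluenesulfonate | COc1ccc(cc1)-c1cc(=O)c2c(OCc3ccccc3)cc(OCc3ccccc3)c(C#COS(=O)(=O)c3ccc(C)cc3)c2o1
F3 | step 6 | 5-ethoxyresorcinol | CCOc1cc(O)cc(O)c1
F4 | step 6 | 1-ethoxy-3,5-bis(methoxymethoxy)benzene | CCOc1cc(OCOC)cc(OCOC)c1
F5 | step 6 | [4-ethoxy-2,6-bis(methoxymethoxy)phenyl]boronic acid | CCOc1cc(OCOC)c(B(O)O)c(OCOC)c1
F6 | step 6 | 5,7-bis(benzyloxy)-8-[4-ethoxy-2,6-bis(methoxymethoxy)phenyl]-4'-methoxyflavone | COc1ccc(cc1)-c1cc(=O)c2c(OCc3ccccc3)cc(OCc3ccccc3)c(c2o1)-c1c(OCOC)cc(OCC)cc1OCOC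
F7 | step 9 | 8-[3-acetyl-6-(benzyloxy)-4-ethoxy-2-hydroxyphenyl]-5,7-bis(benzyloxy)-4'-methoxyflavone | COc1ccc(cc1)-c1cc(=O)c2c(OCc3ccccc3)cc(OCc3ccccc3)c(c2o1)-c1c(OCc3ccccc3)cc(OCC)c(C(C)=O)c1O
F8 | step 9 | 5,7-bis(benzyloxy)-8-{6-(benzyloxy)-4-ethoxy-2-hydroxy-3-[(E)-3-(4-methoxyphenyl)prop-2-enoyl]phenyl}-4'-methoxyflavone | COc1ccc(cc1)-c1cc(=O)c2c(OCc3ccccc3)cc(OCc3ccccc3)c(c2o1)-c1c(OCc3ccccc3)cc(OCC)c(C(=O)/C=C/c3ccc(OC)cc3)c1O
F9 | step 9 | 5,7,7''-tri-O-benzyl-5''-O-ethyl derivative of the target | COc1ccc(cc1)-c1cc(=O)c2c(OCc3ccccc3)cc(OCc3ccccc3)c(c2o1)-c1c(OCc3ccccc3)cc(OCC)c2c(=O)cc(-c3ccc(OC)cc3)oc12
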